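**Retrosynthetic overview**

1. The cyclopentane and the ester-bearing cyclohexene (two C–C bonds, four stereocentres) are opened by a retro intramolecular Diels–Alder reaction, giving a cis-bicyclo[4.2.0]octa-2,4-diene whose cyclobutane carries an (E,E)-dienoate arm and, trans to it, the decenyl chain.
2. The cyclobutane and the other cyclohexene share one bond; cutting it (retro-6π) shows their eight carbons to be one circuit, a trans-7,8-disubstituted cycloocta-1,3,5-triene. Its CH2CHO arm comes from a Claisen shift of a 1,4-trans cycloocta-2,5,7-trienyl vinyl ether.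
3. Key disconnection: the bond between the chain CH2 and the chain-bearing cyclobutane CH, made by copper-catalysed enantioselective anti-SN2' alkylation of meso cyclooctatetraene oxide with bis[(E)-dec-8-enyl]zinc. This one step fixes the absolute configuration from which all eight stereocentres follow.
4. Enabling feature: in the eight-carbon circuit the chain-bearing cyclobutane CH is next to the cyclobutane CH that holds the cyclopentane CH2 (trans), and three bonds away lies the ring-fusion CH common to the cyclopentane and both cyclohexenes. This is the diene-terminus/oxirane-carbon (1,4) pattern of the mirror-symmetric oxide, so the chain carbon is a vinylogous electrophile and the oxygen left on the far carbon later delivers the arm to the neighbouring carbon, anti to the chain.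
5. Ring order: eight-membered ring (bought as cyclooctatetraene) → cyclobutane and cyclohexadiene together (transannular 6π closure) → cyclopentane and cyclohexene together (Diels–Alder).

Key step: step 6

Remark: L is the phosphoramidite from (R)-1,1'-bi-2-naphthol and bis[(S)-1-phenylethyl]amine. Its sense of induction is assumed by analogy with small dialkylzincs; if a pilot run (Mosher ester of the trienol of the key step) shows the opposite sense, the mirror-image ligand is used.

**Route**

Step 1
Reactants: 1 non-8-yn-1-ol
Product: 2 dec-8-yn-1-ol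
Conditions: n-BuLi (2.1 equiv), THF, −78 → 0 °C; MeI (1.05 equiv), 0 °C → rt; aq NH4Cl
Reagents that add atoms: iodomethane, CI
Why: Acetylide alkylation: in the alkoxide–acetylide dianion the carbon terminus is much the better nucleophile toward MeI in THF, so C-methylation should give the methylalkyne without protecting the alcohol.

Step 2
Reactants: 2 dec-8-yn-1-ol
Product: 3 (8E)-dec-8-en-1-ol
Conditions: Na, NH3 (l), THF, −33 °C; solid NH4Cl
Reagents that add atoms: none
Why: Dissolving-metal reduction of an internal alkyne: the vinyl radical anion/vinyl anion relaxes to the trans form before protonation, which sets the E alkene of the chain.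

Step 3
Reactants: 3 (8E)-dec-8-en-1-ol
Product: 4 (2E)-10-iododec-2-ene
Conditions: I2, PPh3, imidazole, CH2Cl2, 0 °C → rt
Reagents that add atoms: iodine, II
Why: Appel-type iodination: the alkoxyphosphonium iodide of the primary alcohol is displaced by iodide in an SN2 step, and the remote alkene is not touched.

Step 4
Reactants: 4 (2E)-10-iododec-2-ene
Product: 5 bis[(8E)-dec-8-en-1-yl]zinc
Conditions: Et2Zn (neat, 3 equiv), CuI (0.3 mol %), 50 °C; volatiles removed at 50 °C in vacuo; taken up in toluene
Reagents that add atoms: diethylzinc, CC[Zn]CC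
Why: Iodine–zinc exchange on a primary iodide, driven to the dialkylzinc by removal of volatile EtI and excess Et2Zn, should give a salt-free reagent in which the isolated alkene is inert.

Step 5
Reactants: 6 cycloocta-1,3,5,7-tetraene
Product: 7 cyclooctatetraene oxide (cis-9-oxabicyclo[6.1.0]nona-2,4,6-triene, meso)
Conditions: mCPBA (1.0 equiv), NaHCO3, CH2Cl2, 0 °C → rt
Reagents that add atoms: 3-chloroperoxybenzoic acid, OOC(=O)c1cccc(Cl)c1
Why: Prilezhaev epoxidation of one cis alkene of the tub-shaped tetraene gives the cis-fused, mirror-symmetric oxide, and the stoichiometry holds it at mono-oxidation.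

Step 6
Reactants: 7 cyclooctatetraene oxide; 5 bis[(8E)-dec-8-en-1-yl]zinc
Product: 8 (1R,4R)-4-[(8E)-dec-8-en-1-yl]cycloocta-2,5,7-trien-1-ol (OH and chain trans across the ring)
Conditions: Cu(OTf)2 (3 mol %), L (6 mol %), 5 (1.5 equiv), toluene, −78 → −10 °C; aq NH4Cl
Reagents that add atoms: none
Why: Transmetallation of 5 to the copper–phosphoramidite complex gives a monovalent alkylcopper that binds the diene terminus C4 of the oxide on the face opposite the oxirane oxygen, adds oxidatively with anti-SN2' cleavage of the allylic C–O bond, and forms the chain–C4 bond by reductive elimination from the trivalent σ-allylcopper, releasing the zinc alkoxide of 8. The closest known reaction type is the copper–phosphoramidite-catalysed enantioselective SN2' opening of cyclic 1,3-diene monoepoxides by dialkylzincs, which includes the desymmetrisation of cyclooctatetraene oxide itself with simple dialkylzincs. No ring is closed; the temporary oxirane is opened and the eight-membered ring is kept for the later transannular closure. C4 is set by the chiral ligand, which chooses one of the two enantiotopic diene termini of the meso oxide, and by the anti course of the substitution, which puts the chain trans to the C1 oxygen; C1 keeps its oxirane configuration, so the same choice fixes it. The step needs 1,4-opening rather than 1,2-, 1,6- or 1,8-opening and no Lewis-acid ring contraction of the oxide: the tub shape of the ring holds neighbouring double bonds far from coplanar, so only the alkene directly allylic to the C–O bond relays the substitution, and the soft copper nucleophile, salt-free zinc reagent, toluene and low temperature keep the hard pathways out. Both stereocentres of 8 then direct everything downstream: the C1 oxygen hands the two-carbon arm to C3 on its own face in the Claisen step, and the pair C3/C4 becomes the trans-disubstituted edge of the cyclobutane.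

Step 7
Reactants: 8 (1R,4R)-4-[(8E)-dec-8-en-1-yl]cycloocta-2,5,7-trien-1-ol
Product: 9 (1R,4R)-4-[(8E)-dec-8-en-1-yl]cycloocta-2,5,7-trien-1-yl vinyl ether
Conditions: Hg(OAc)2 (0.3 equiv), Et3N (0.3 equiv), ethyl vinyl ether (solvent), 35 °C; K2CO3; Et3N-deactivated silica
Reagents that add atoms: ethyl vinyl ether, C=COCC
Why: Mercury-catalysed vinyl exchange (transetherification) takes place at oxygen only, so neither stereocentre is touched, and the amine buffer protects the easily ionised bis-allylic C–O bond.

Step 8
Reactants: 9 (1R,4R)-4-[(8E)-dec-8-en-1-yl]cycloocta-2,5,7-trien-1-yl vinyl ether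
Product: 12 2-{trans-8-[(8E)-dec-8-en-1-yl]-cis-bicyclo[4.2.0]octa-2,4-dien-7-yl}acetaldehyde (CH2CHO arm endo, that is cis to the cyclohexadiene ring; chain exo), via cyclooctatriene aldehyde 10 (not isolated), via arm-exo bicyclic aldehyde 11 (not isolated)
Conditions: toluene (0.02 M), BHT, base-washed sealed tube, 90 °C; chromatography on Et3N-deactivated silica, only pure 12 collected; all fractions containing 11 pooled and reheated under the same conditions (repeated)
Reagents that add atoms: none
Why: Claisen rearrangement through the isolated ring alkene (the shift that creates the fully conjugated triene) should deliver the CH2CHO arm suprafacially to C3 on the face the oxygen occupied, hence trans to the chain, and the trans-7,8-disubstituted cycloocta-1,3,5-triene 10 then closes by thermal disrotatory 6π electrocyclisation on either face to 12 or its ring-face diastereomer 11 (arm exo, chain endo) without change at the two substituted cyclobutane carbons; because 11 reopens to 10 at the bath temperature, reheating the pooled 11-containing fractions should funnel the material into 12.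

Step 9
Reactants: 12 arm-endo bicyclic aldehyde; 13 trimethyl 4-phosphonocrotonate
Product: 14 methyl (2E,4E)-6-{trans-8-[(8E)-dec-8-en-1-yl]-cis-bicyclo[4.2.0]octa-2,4-dien-7-yl}hexa-2,4-dienoate (dienoate arm endo, chain exo)
Conditions: 13, LiHMDS, THF, −78 °C; then 12, −78 → 0 °C
Reagents that add atoms: none
Why: Horner–Wadsworth–Emmons olefination with the lithiated crotonate phosphonate reacting at the carbon next to phosphorus should give the (2E,4E)-dienoate, the stabilised phosphonate favouring the E alkene, and at 0 °C or below the bicycle cannot reopen, so the four ring stereocentres are untouched.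

Step 10
Reactants: 14 arm-endo bicyclic (2E,4E)-dienoate
Product: 17 CNP0133550.1 (target), via cyclooctatriene dienoate 15 (not isolated), via arm-exo bicyclic dienoate 16 (not isolated)
Conditions: toluene (0.01 M), BHT, sealed tube, 110 °C
Reagents that add atoms: none
Why: Intramolecular Diels–Alder reaction of the arm dienoate (diene) with the nearer ring alkene (dienophile): in 14 the arm lies over the cyclohexadiene and the three-atom tether admits a single geometry (addition to the cyclobutane-side face of the ring alkene with the inner diene carbons turned away from the ring carbons, the other orientation running into the cyclobutane), which with the E,E diene should set all four new stereocentres as in the target, while the fraction of 14 that reopens by retro-6π to 15 and recloses on the other face to 16 (like any arm-exo material carried over from step 8) cannot cyclise and returns through 15 to 14.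

**Compound list**

1 | non-8-yn-1-ol | OCCCCCCCC#C | starting material
2 | dec-8-yn-1-ol | OCCCCCCCC#CC | intermediate
3 | (8E)-dec-8-en-1-ol | OCCCCCCC/C=C/C | intermediate
4 | (2E)-10-iododec-2-ene | ICCCCCCC/C=C/C | intermediate
5 | bis[(8E)-dec-8-en-1-yl]zinc | C/C=C/CCCCCCC[Zn]CCCCCCC/C=C/C | intermediate
6 | cycloocta-1,3,5,7-tetraene | C1=CC=CC=CC=C1 | starting material
7 | cyclooctatetraene oxide (meso, cis-fused) | O1[C@H]2/C=C\C=C/C=C\[C@@H]12 | intermediate
8 | (1R,4R)-4-[(8E)-dec-8-en-1-yl]cycloocta-2,5,7-trien-1-ol | C/C=C/CCCCCCC[C@@H]1/C=C\C=C/[C@@H](O)/C=C\1 | intermediate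
9 | vinyl ether of 8 | C/C=C/CCCCCCC[C@@H]1/C=C\C=C/[C@@H](OC=C)/C=C\1 | intermediate
10 | 2-{(1R,8R)-8-[(8E)-dec-8-en-1-yl]cycloocta-2,4,6-trien-1-yl}acetaldehyde (trans) | C/C=C/CCCCCCC[C@@H]1/C=C\C=C/C=C\[C@H]1CC=O | intermediate
11 | bicyclic aldehyde, arm exo, chain endo | C/C=C/CCCCCCC[C@@H]1[C@@H]2C=CC=C[C@@H]2[C@H]1CC=O | intermediate
12 | bicyclic aldehyde, arm endo, chain exo | C/C=C/CCCCCCC[C@@H]1[C@H]2C=CC=C[C@H]2[C@H]1CC=O | intermediate
13 | trimethyl 4-phosphonocrotonate | COC(=O)/C=C/CP(=O)(OC)OC | starting material
14 | bicyclic (2E,4E)-dienoate, arm endo | C/C=C/CCCCCCC[C@@H]1[C@H]2C=CC=C[C@H]2[C@H]1C/C=C/C=C/C(=O)OC | intermediate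
15 | cyclooctatriene (2E,4E)-dienoate (trans-7,8) | C/C=C/CCCCCCC[C@@H]1/C=C\C=C/C=C\[C@H]1C/C=C/C=C/C(=O)OC | intermediate
16 | bicyclic (2E,4E)-dienoate, arm exo | C/C=C/CCCCCCC[C@@H]1[C@@H]2C=CC=C[C@@H]2[C@H]1C/C=C/C=C/C(=O)OC | intermediate
17 | CNP0133550.1 | C/C=C/CCCCCCC[C@@H]1[C@H]2C=C[C@@H]3[C@@H]4[C@H]2[C@H]1C[C@H]4C=C[C@H]3C(=O)OC | target

**Totals**

Total step count: 10.
Longest linear sequence: 9 steps (steps 1, 2, 3, 4, 6, 7, 8, 9, 10, from non-8-yn-1-ol); 6 steps from cyclooctatetraene.

**Steps most likely to fail**

Step 6. What may go wrong: with the long-chain zinc reagent the catalyst may discriminate poorly between the two enantiotopic diene termini, and 1,2-opening or Lewis-acid ring contraction of the oxide may compete. Fallback (sets out from 4 and 7, comes back at 8): iodide 4 is treated with t-BuLi (2 equiv, Et2O–pentane, −78 °C) to give (E)-dec-8-enyllithium F1, and CuBr·SMe2 (0.5 equiv) converts this into lithium bis[(E)-dec-8-enyl]cuprate F2. Stoichiometric anti-SN2' opening of oxide 7 (Et2O, −78 → −40 °C) should give the racemic trans-trienol F3. Esterification with (S)-O-methylmandelic acid (DCC, DMAP, CH2Cl2) gives the (1R,4R) mandelate F4 and the (1S,4S) mandelate F5, which are separated by chromatography on Et3N-deactivated silica. K2CO3 in MeOH on F4 returns alcohol 8.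

Step 8. What may go wrong: the [3,3] shift may run in part through the diene-terminus alkene on the other side of the oxygen-bearing carbon, and 1,5-hydrogen shifts of the cyclooctatriene may set in at the temperature the neutral rearrangement needs. Fallback (sets out from 8, comes back at 12): the rearrangement is moved to the ester-enolate level, where it runs below room temperature. Alcohol 8 is acetylated (Ac2O, Et3N, DMAP, CH2Cl2, 0 °C) to the acetate F6. LDA and TMSCl (THF, −78 °C) give the silyl ketene acetal F7, which should undergo Ireland–Claisen rearrangement on warming to room temperature to the cyclooctatriene silyl ester F8; this closes in the flask to the bicyclic silyl esters F9. LiAlH4 (Et2O, 0 °C) reduces these to the bicyclic primary alcohols F10, and Dess–Martin periodinane with NaHCO3 gives aldehyde 12 together with its arm-exo isomer 11, which are separated and recycled as in step 8.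

Step 10. What may go wrong: cycloaddition of the ester-substituted diene may be slow enough that 1,5-hydrogen shifts and dimerisation of the cyclohexadiene compete. Fallback (sets out from 14, comes back at 17): the cycloaddition is run at the aldehyde oxidation level, where the diene is a much stronger acceptor. i-Bu2AlH (CH2Cl2, −78 °C) reduces 14 to the bicyclic dienol F11, and MnO2 (CH2Cl2, rt) gives the bicyclic dienal F12. Heating (toluene, 80 °C) should close this to the tetracyclic aldehyde F13. NaClO2/NaH2PO4/2-methylbut-2-ene (t-BuOH–H2O, 0 °C) gives the tetracyclic acid F14, and TMSCHN2 (MeOH–toluene, 0 °C) gives 17.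

**Further compounds**

F1 | step 6 | (E)-dec-8-enyllithium | [Li]CCCCCCC/C=C/C
F2 | step 6 | lithium bis[(E)-dec-8-enyl]cuprate | [Li+].C/C=C/CCCCCCC[Cu-]CCCCCCC/C=C/C
F3 | step 6 | racemic trans-trienol (both enantiomers) | C/C=C/CCCCCCC[C@@H]1/C=C\C=C/[C@@H](O)/C=C\1.C/C=C/CCCCCCC[C@H]1/C=C\C=C/[C@H](O)/C=C\1
F4 | step 6 | (1R,4R) mandelate | C/C=C/CCCCCCC[C@@H]1/C=C\C=C/[C@@H](OC(=O)[C@@H](OC)c2ccccc2)/C=C\1
F5 | step 6 | (1S,4S) mandelate | C/C=C/CCCCCCC[C@H]1/C=C\C=C/[C@H](OC(=O)[C@@H](OC)c2ccccc2)/C=C\1
F6 | step 8 | acetate of 8 | C/C=C/CCCCCCC[C@@H]1/C=C\C=C/[C@@H](OC(C)=O)/C=C\1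
F7 | step 8 | silyl ketene acetal | C/C=C/CCCCCCC[C@@H]1/C=C\C=C/[C@@H](OC(=C)O[Si](C)(C)C)/C=C\1
F8 | step 8 | cyclooctatriene silyl ester | C/C=C/CCCCCCC[C@@H]1/C=C\C=C/C=C\[C@H]1CC(=O)O[Si](C)(C)C
F9 | step 8 | bicyclic silyl esters (arm endo and arm exo) | C/C=C/CCCCCCC[C@@H]1[C@H]2C=CC=C[C@H]2[C@H]1CC(=O)O[Si](C)(C)C.C/C=C/CCCCCCC[C@@H]1[C@@H]2C=CC=C[C@@H]2[C@H]1CC(=O)O[Si](C)(C)C
F10 | step 8 | bicyclic primary alcohols (arm endo and arm exo) | C/C=C/CCCCCCC[C@@H]1[C@H]2C=CC=C[C@H]2[C@H]1CCO.C/C=C/CCCCCCC[C@@H]1[C@@H]2C=CC=C[C@@H]2[C@H]1CCO
F11 | step 10 | bicyclic dienol (arm endo) | C/C=C/CCCCCCC[C@@H]1[C@H]2C=CC=C[C@H]2[C@H]1C/C=C/C=C/CO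
F12 | step 10 | bicyclic dienal (arm endo) | C/C=C/CCCCCCC[C@@H]1[C@H]2C=CC=C[C@H]2[C@H]1C/C=C/C=C/C=O
F13 | step 10 | tetracyclic aldehyde | C/C=C/CCCCCCC[C@@H]1[C@H]2C=C[C@@H]3[C@@H]4[C@H]2[C@H]1C[C@H]4C=C[C@H]3C=O
F14 | step 10 | tetracyclic acid | C/C=C/CCCCCCC[C@@H]1[C@H]2C=C[C@@H]3[C@@H]4[C@H]2[C@H]1C[C@H]4C=C[C@H]3C(=O)O
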